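## Analysis of the target

Target 30 is a linear heptamer of benzene rings, lettered A to G, joined by six diaryl ether oxygens and carrying seventeen free phenolic hydroxyls. It has no stereocentre and no ring fusion, and the ether axes rotate freely, so the problem is one of connectivity and of telling oxygens apart. Ring A is a 2,4,6-trihydroxyphenoxy end and ring G a 3,4,5-trihydroxyphenoxy end. Rings B, C, E and F each take the incoming ether oxygen on C1, carry their own outgoing oxygen on C4 and have hydroxyls on C3 and C5. Ring D is the only pentaoxygenated ring: the oxygen from ring C sits on C1, its own oxygen to ring E on the neighbouring C2, hydroxyls on C3 to C5 and hydrogen on C6. Every ether oxygen is therefore bound on one side to a carbon flanked by two oxygen-bearing carbons, and such hindered, electron-rich phenols are poor partners in copper- or palladium-mediated arylation. The free polyphenol, with 1,2,3-trihydroxy arrays in rings D and G, is oxidised easily by air, so the hydroxyls have to travel as ethers and sixteen of them must fall in the last step. The strategy rests on rings B and C: in each, C1 has two CH neighbours and lies para to the ring's own oxygen on C4, which sits between the oxygenated C3 and C5, and that is the skeleton of syringic acid 1 with the carboxyl carbon taken out.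

## Retrosynthetic reasoning

Target 30 is traced back to 29 by cutting all sixteen alkyl–oxygen bonds in one operation. The alkyl groups are already present on the purchased building blocks, and the diaryl ether bonds resist the Lewis acid, so nothing else is at stake in this step.

Phenol 29 is cut at the aryl C–O bonds on C1 of rings G, F and E in turn, leading through 26 and 23 to phenol 19 and three units of fluoroaldehyde 20. In each of these rings C1 is para to the hindered oxygen on C4. If that oxygen is held as a formyl carbon, C1 becomes an electrophile for the hindered phenoxide of the growing chain, and a peracid-induced aryl migration then turns the formyl carbon into the next phenol (aldehydes 27, 24, 21; formates 28, 25, 22). Two steps per ring are needed, and no position of the electron-rich chain has to be functionalised after assembly.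

Ring D cannot be introduced by the same aldehyde, because its C1 is ortho, not para, to the oxygen that goes on to ring E, and a fluoride there would be deactivated by a para methoxy group. Phenol 19 is therefore cut at the bond between the ring C oxygen and ring D C1, back to phenol 11 and bromoquinone 16 by way of quinone 17 and hydroquinone 18. In 16 the bromine-bearing carbon becomes C1, the neighbouring carbonyl becomes the oxygen for ring E, and the far carbonyl becomes the oxygen on C5. The dimethoxyquinone core is symmetric, so direct substitution and attack at the neighbouring CH lead to the same 17. The two hydroxyls of 18 differ in hindrance: the one needed as nucleophile lies between a methoxy and the bulky aryloxy group, the other has a CH neighbour. The second is capped as an isopropyl ether, not a methyl ether, because a secondary halide distinguishes the two sites better and the isopropyl group falls with the methyl groups at the end.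

Bromoquinone 16 comes from aldehyde 12 by bromination to 13, aryl migration to phenol 15 through formate 14, and oxidative demethylation.

Phenol 11 is traced to benzyl ether 10. The benzyl group marks the one oxygen of ring C that must be freed later and is expected to pass through the nickel step.

Trimer 10 is cut at both remaining ether bonds, ring A oxygen to ring B C1 and ring B oxygen to ring C C1, by putting a carbonyl group back between each aryl carbon and the oxygen. This gives depside 8 (the second ester through mono-ether 9). The cut is made here because these two carbons are exactly where 1 carries its carboxyl group, and because a hindered phenol that resists arylation is acylated without trouble. Two hindered ether bonds are set in one operation, and rings B and C both come from one commodity acid. The forward reaction must excise both carbonyl groups and keep each aryloxide paired with its own aryl group.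

Depside 8 is cut at its two ester bonds: phenol 7 and acid chloride 4 give 8, 7 comes from benzyl ether 6, and 6 from phenol 5 and the same chloride 4. Chloride 4 is made once from acid 3 in a single batch that serves both acylations. Acid 3 is the benzyl ether of 1, made through ester 2.

## Alternatives that were turned down

Alternative 1: Ring F would be built, not bought. The ring bond between the carbon carrying the ring G ether and a neighbouring hydroxylated carbon is cut, which leads to pyranone A2, 4-(4-bromo-2,6-dimethoxyphenoxy)-6-[(3,4,5-trimethoxyphenoxy)methyl]pyran-2-one. In the forward step a magnesium alkoxide opens the lactone of A2 to a keto ester. The methylene carbon bearing the ring G ether is then acylated by the freed ester carbonyl, and aromatisation gives resorcinol A1.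
- For: the most hindered ether of ring F is made by alkylating a phenol on an sp3 carbon before the ring exists. The step needs only base. Recyclisation of pyranones to resorcinols is classical, so this key step stands on firmer ground than a nickel step not yet shown on such benzoates.
- Against: one ring and two ethers are gained from a precursor that itself needs several steps. The 4-aryloxy group of A2 is a vinylogous ester leaving group that the alkoxide can displace. The two new hydroxyls of A1 need methylation. The bromine of A1 must later be joined to the hindered oxygen on C2 of ring D, which brings back the metal-mediated arylation of a di-ortho-substituted phenol.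
- Comparison: the chosen route takes rings B and C from 1, sets both of their ethers in one step, and attaches the later rings by substitution on an aldehyde-activated fluoride.

Alternative 2: Two C–C bonds of ring B are cut, leading to cyclobutenone A4, 4-[4-(benzyloxy)-3,5-dimethoxyphenoxy]-3-ethoxycyclobut-2-en-1-one, and ethynyl ether A5, 2-(ethynyloxy)-1,3,5-trimethoxybenzene. On heating, A4 opens to a vinylketene that adds to A5 in a (2+2) sense. The new cyclobutenone opens, the dienylketene closes by a 6π process, and tautomerisation gives phenol A3.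
- For: the positions of both ethers are fixed by the mechanism, both exist before the ring does, and no metal is involved. Alkynyl ethers are established partners in this benzannulation, so the outcome is more predictable than that of the chosen key step.
- Against: A5, the ethynyl ether of a hindered electron-rich phenol, needs a multistep preparation and is thermally fragile. A4 needs a ketene cycloaddition of its own. A3 carries a free hydroxyl and an ethyl ether where the route needs uniform protection. Only ring B is made, in more steps than the whole depside 8.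
- Comparison: the chosen route gives up this regiochemical certainty in return for a much shorter path in which ring B is simply 1.

Alternative 3: Ring A is cut between the ether-bearing carbon and a neighbouring hydroxylated carbon, leading to keto ester A7, methyl 6-[4-(benzyloxy)-3,5-dimethoxyphenoxy]-3,5-dioxohexanoate. Base would make the terminal carbon 6 attack the ester carbonyl to give phloroglucinol A6.
- For: the hindered ether is made by a plain alkylation on an sp3 carbon, and the reagents are trivial. On simplicity of reagents it is stronger than the chosen route.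
- Against: carbon 6 is the least acidic position of A7, and closure through the enol oxygen to pyranone A8 is the easier reaction. A6 is a free, air-sensitive phloroglucinol whose O-methylation competes with C-methylation. One ether is gained per ring built, although ring A can be bought as phenol 5.
- Comparison: the chosen route buys ring A and spends its one uncertain step on two ether bonds at once.

Key step: step 6

Remark: the target is taken as drawn, achiral and without stereo elements, and compounds 1, 5, 12 and 20 are taken as purchasable.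
Shorthand: ABC-oxy, ABCD-oxy, ABCDE-oxy and ABCDEF-oxy are the aryloxy groups left when the phenolic hydrogen is removed from 11, 19, 23 and 26.

## Route

Step 1
Reactants: 1 syringic acid (4-hydroxy-3,5-dimethoxybenzoic acid)
Product: 3 4-(benzyloxy)-3,5-dimethoxybenzoic acid, via benzyl ester 2 (not isolated)
Conditions: BnBr, K2CO3, DMF, 60 °C; then NaOH, H2O/MeOH/THF, 60 °C; HCl to pH 2
Reagents that add atoms: benzyl bromide, BrCc1ccccc1; sodium hydroxide, [Na+].[OH-]
Why: Williamson benzylation of phenoxide and carboxylate alike, then saponification of the benzyl ester alone; the aryl benzyl ether is inert to hydroxide.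

Step 2
Reactants: 3 4-(benzyloxy)-3,5-dimethoxybenzoic acid
Product: 4 4-(benzyloxy)-3,5-dimethoxybenzoyl chloride
Conditions: (COCl)2 (1.5 equiv), cat. DMF, CH2Cl2, 0 °C to rt; evaporate, strip with toluene; crude solid kept under argon, one batch divided between steps 3 and 5
Reagents that add atoms: oxalyl chloride, ClC(=O)C(=O)Cl
Why: Acid chloride formation through the chloroiminium salt made from DMF and oxalyl chloride; the benzyl and methyl ethers are inert, and the only other products are gases, so the crude chloride can be used as it is for both acylations.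

Step 3
Reactants: 4 4-(benzyloxy)-3,5-dimethoxybenzoyl chloride; 5 2,4,6-trimethoxyphenol
Product: 6 2,4,6-trimethoxyphenyl 4-(benzyloxy)-3,5-dimethoxybenzoate
Conditions: Et3N, cat. DMAP, CH2Cl2, 0 °C to rt
Reagents that add atoms: none
Why: DMAP-catalysed O-acylation of a phenol by an acid chloride; the hindered phenol reacts readily because the acyl carbon has no ortho substituent.

Step 4
Reactants: 6 2,4,6-trimethoxyphenyl 4-(benzyloxy)-3,5-dimethoxybenzoate
Product: 7 2,4,6-trimethoxyphenyl 4-hydroxy-3,5-dimethoxybenzoate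
Conditions: H2 (1 atm), Pd/C (10%), EtOAc, rt
Reagents that add atoms: none
Why: Hydrogenolysis of the benzylic C–O bond on palladium; the aryl ester and the methyl ethers are not touched.

Step 5
Reactants: 4 4-(benzyloxy)-3,5-dimethoxybenzoyl chloride; 7 2,4,6-trimethoxyphenyl 4-hydroxy-3,5-dimethoxybenzoate
Product: 8 2,6-dimethoxy-4-[(2,4,6-trimethoxyphenoxy)carbonyl]phenyl 4-(benzyloxy)-3,5-dimethoxybenzoate (the A–B–C depside)
Conditions: 4 (1.2 equiv), Et3N, DMAP, CH2Cl2, rt
Reagents that add atoms: none
Why: Second O-acylation of the same kind; the phenol of 7 is hindered and made less nucleophilic by its para ester, so the acylpyridinium formed with DMAP is used to drive it.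

Step 6
Reactants: 8 the A–B–C depside
Product: 10 2-{4-[4-(benzyloxy)-3,5-dimethoxyphenoxy]-3,5-dimethoxyphenoxy}-1,3,5-trimethoxybenzene (ABC trimer benzyl ether), via mono-decarbonylated ester 9 (not isolated)
Conditions: Ni(cod)2 (20 mol %), 3,4-bis(dicyclohexylphosphino)thiophene (40 mol %), K3PO4 (3 equiv), m-xylene, 0.03 M, 150 °C, slow argon sweep
Reagents that add atoms: none
Why: Proposed new method: zerovalent nickel on the electron-rich bisphosphine should insert into each acyl C–O bond to give an aroylnickel aryloxide, which loses CO by migration of the aryl group to nickel and then forms the diaryl ether by C–O reductive elimination from divalent nickel; the closest known reaction type is the decarbonylative etherification of aryl azinecarboxylates with this catalyst, whereas electron-rich benzoates of 2,6-disubstituted phenols and a twofold version have not been shown. The ester on the ring B oxygen should react first, because its leaving aryloxide carries a para ester group, so 9 is the expected intermediate and the 2,4,6-trimethoxyphenyl ester follows. No ring closes and no stereocentre is formed. The step needs decarbonylation to outrun acyl transfer, hydrolysis and exchange of aryloxides between nickel centres, and it needs insertion into the acyl C–O bond, not into an aryl C–O bond. Three features of 8 help: both aroyl rings have hydrogen at both ortho positions, which eases insertion and aryl migration; both aryloxide carbons are flanked by two methoxy groups, which keeps nickel out of the aryl C–O bonds and should press the reductive elimination forward; and the para oxygen of each aroyl ring is twisted out of conjugation by its methoxy neighbours, so the carbonyl groups are less deactivated than the substitution suggests. Anhydrous K3PO4, dilution and the argon sweep that carries CO away are meant to hold down hydrolysis, crossover and catalyst poisoning.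

Step 7
Reactants: 10 ABC trimer benzyl ether
Product: 11 4-[2,6-dimethoxy-4-(2,4,6-trimethoxyphenoxy)phenoxy]-2,6-dimethoxyphenol (ABC phenol)
Conditions: H2 (1 atm), Pd/C (10%), EtOAc/EtOH, rt
Reagents that add atoms: none
Why: Hydrogenolysis of the one benzyl ether; diaryl ethers and methyl ethers are stable to these conditions.

Step 8
Reactants: 12 2,3,4-trimethoxybenzaldehyde
Product: 13 5-bromo-2,3,4-trimethoxybenzaldehyde
Conditions: NBS, DMF, rt
Reagents that add atoms: N-bromosuccinimide, O=C1CCC(=O)N1Br
Why: Electrophilic aromatic bromination at C5, ortho to the 4-methoxy and para to the 2-methoxy group; the C6 isomer would give the same quinone 16 later, since the dimethoxyquinone core is symmetric.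

Step 9
Reactants: 13 5-bromo-2,3,4-trimethoxybenzaldehyde
Product: 15 5-bromo-2,3,4-trimethoxyphenol, via formate 14 (not isolated)
Conditions: mCPBA, CH2Cl2, 0 °C to rt; aq Na2S2O3 wash; then K2CO3, MeOH, rt
Reagents that add atoms: 3-chloroperbenzoic acid, O=C(OO)c1cccc(Cl)c1
Why: Baeyer–Villiger (Dakin-type) oxidation; the aryl group migrates because it carries methoxy groups ortho and para to the formyl group, and the formate is cleaved by methanolysis.

Step 10
Reactants: 15 5-bromo-2,3,4-trimethoxyphenol
Product: 16 5-bromo-2,3-dimethoxycyclohexa-2,5-diene-1,4-dione (bromoquinone)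
Conditions: (NH4)2Ce(NO3)6 (2.2 equiv), MeCN/H2O, 0 °C
Reagents that add atoms: water, O
Why: Oxidative demethylation of a 4-methoxyphenol by tetravalent cerium: two one-electron oxidations, addition of water at C4 and loss of methanol give the para-quinone.

Step 11
Reactants: 11 ABC phenol; 16 bromoquinone
Product: 17 5-(ABC-oxy)-2,3-dimethoxycyclohexa-2,5-diene-1,4-dione
Conditions: Cs2CO3 (1.1 equiv), MeCN, 0 °C to rt, argon, phenoxide added slowly to 16
Reagents that add atoms: none
Why: Addition–elimination of a phenoxide on a haloquinone; direct displacement of bromide and attack at the neighbouring CH followed by loss of HBr give the same product because the quinone core is symmetric, and the methoxy-bearing carbons are less electrophilic and carry a poorer leaving group.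

Step 12
Reactants: 17 5-(ABC-oxy)-2,3-dimethoxycyclohexa-2,5-diene-1,4-dione
Product: 19 2-(ABC-oxy)-5,6-dimethoxy-4-(propan-2-yloxy)phenol, via hydroquinone 18 (not isolated)
Conditions: Na2S2O4, THF/H2O, rt; phase separation under argon; then 2-bromopropane (1.3 equiv), K2CO3, DMF, 40 °C
Reagents that add atoms: 2-bromopropane, CC(C)Br
Why: Dithionite reduction of the quinone, then Williamson etherification under steric control: the hydroxyl next to C6–H should be alkylated and the one between the methoxy and the bulky aryloxy group should not, a difference that a secondary bromide widens; limiting the bromide guards against double alkylation.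

Step 13
Reactants: 19 2-(ABC-oxy)-5,6-dimethoxy-4-(propan-2-yloxy)phenol; 20 4-fluoro-2,6-dimethoxybenzaldehyde
Product: 21 2,6-dimethoxy-4-(ABCD-oxy)benzaldehyde
Conditions: Cs2CO3, DMF, 100 °C, argon
Reagents that add atoms: none
Why: Nucleophilic aromatic substitution of a fluoride para to a formyl group; the attacked carbon has two CH neighbours, so even this di-ortho-substituted phenoxide can reach it.

Step 14
Reactants: 21 2,6-dimethoxy-4-(ABCD-oxy)benzaldehyde
Product: 23 2,6-dimethoxy-4-(ABCD-oxy)phenol, via formate 22 (not isolated)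
Conditions: mCPBA, CH2Cl2, 0 °C to rt; aq Na2S2O3 wash; then K2CO3, MeOH, rt
Reagents that add atoms: 3-chloroperbenzoic acid, O=C(OO)c1cccc(Cl)c1
Why: Baeyer–Villiger oxidation with migration of the 2,6-dimethoxyaryl group; the peracid is removed before the formate is cleaved, so the free phenol never meets the oxidant.

Step 15
Reactants: 23 2,6-dimethoxy-4-(ABCD-oxy)phenol; 20 4-fluoro-2,6-dimethoxybenzaldehyde
Product: 24 2,6-dimethoxy-4-(ABCDE-oxy)benzaldehyde
Conditions: Cs2CO3, DMF, 100 °C, argon
Reagents that add atoms: none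
Why: Same nucleophilic aromatic substitution as in step 13, now with a 2,6-dimethoxyphenoxide, the standard nucleophile for this fluoroaldehyde.

Step 16
Reactants: 24 2,6-dimethoxy-4-(ABCDE-oxy)benzaldehyde
Product: 26 2,6-dimethoxy-4-(ABCDE-oxy)phenol, via formate 25 (not isolated)
Conditions: mCPBA, CH2Cl2, 0 °C to rt; aq Na2S2O3 wash; then K2CO3, MeOH, rt
Reagents that add atoms: 3-chloroperbenzoic acid, O=C(OO)c1cccc(Cl)c1
Why: Baeyer–Villiger oxidation and formate methanolysis as in step 14.

Step 17
Reactants: 26 2,6-dimethoxy-4-(ABCDE-oxy)phenol; 20 4-fluoro-2,6-dimethoxybenzaldehyde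
Product: 27 2,6-dimethoxy-4-(ABCDEF-oxy)benzaldehyde
Conditions: Cs2CO3, DMF, 100 °C, argon
Reagents that add atoms: none
Why: Third nucleophilic aromatic substitution of the same kind, bringing in ring G.

Step 18
Reactants: 27 2,6-dimethoxy-4-(ABCDEF-oxy)benzaldehyde
Product: 29 2,6-dimethoxy-4-(ABCDEF-oxy)phenol, via formate 28 (not isolated)
Conditions: mCPBA, CH2Cl2, 0 °C to rt; aq Na2S2O3 wash; then K2CO3, MeOH, rt
Reagents that add atoms: 3-chloroperbenzoic acid, O=C(OO)c1cccc(Cl)c1
Why: Baeyer–Villiger oxidation and methanolysis give the 4-hydroxyl of ring G, which needs no further protection.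

Step 19
Reactants: 29 2,6-dimethoxy-4-(ABCDEF-oxy)phenol
Product: 30 the target heptamer CNP0304148.0 with seventeen free hydroxyls
Conditions: BBr3 (30 equiv), CH2Cl2, −78 °C to rt; then H2O, 0 °C, work-up under argon
Reagents that add atoms: none
Why: Lewis-acid cleavage of alkyl aryl ethers: boron binds each ether oxygen and bromide removes the methyl or isopropyl group, while the diaryl ether bonds offer no carbon that bromide can attack; hydrolysis of the aryl borates frees the phenols.

## Compound list

1 | syringic acid (4-hydroxy-3,5-dimethoxybenzoic acid) | COc1cc(C(=O)O)cc(OC)c1O | starting material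
2 | benzyl 4-(benzyloxy)-3,5-dimethoxybenzoate | COc1cc(C(=O)OCc2ccccc2)cc(OC)c1OCc1ccccc1 | intermediate
3 | 4-(benzyloxy)-3,5-dimethoxybenzoic acid | COc1cc(C(=O)O)cc(OC)c1OCc1ccccc1 | intermediate
4 | 4-(benzyloxy)-3,5-dimethoxybenzoyl chloride | COc1cc(C(=O)Cl)cc(OC)c1OCc1ccccc1 | intermediate
5 | 2,4,6-trimethoxyphenol | COc1cc(OC)c(O)c(OC)c1 | starting material
6 | 2,4,6-trimethoxyphenyl 4-(benzyloxy)-3,5-dimethoxybenzoate | COc1cc(OC)c(OC(=O)c2cc(OC)c(OCc3ccccc3)c(OC)c2)c(OC)c1 | intermediate
7 | 2,4,6-trimethoxyphenyl 4-hydroxy-3,5-dimethoxybenzoate | COc1cc(OC)c(OC(=O)c2cc(OC)c(O)c(OC)c2)c(OC)c1 | intermediate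
8 | 2,6-dimethoxy-4-[(2,4,6-trimethoxyphenoxy)carbonyl]phenyl 4-(benzyloxy)-3,5-dimethoxybenzoate (A–B–C depside) | COc1cc(OC)c(OC(=O)c2cc(OC)c(OC(=O)c3cc(OC)c(OCc4ccccc4)c(OC)c3)c(OC)c2)c(OC)c1 | intermediate
9 | 2,4,6-trimethoxyphenyl 4-[4-(benzyloxy)-3,5-dimethoxyphenoxy]-3,5-dimethoxybenzoate | COc1cc(OC)c(OC(=O)c2cc(OC)c(Oc3cc(OC)c(OCc4ccccc4)c(OC)c3)c(OC)c2)c(OC)c1 | intermediate
10 | 2-{4-[4-(benzyloxy)-3,5-dimethoxyphenoxy]-3,5-dimethoxyphenoxy}-1,3,5-trimethoxybenzene (ABC trimer benzyl ether) | COc1cc(OC)c(Oc2cc(OC)c(Oc3cc(OC)c(OCc4ccccc4)c(OC)c3)c(OC)c2)c(OC)c1 | intermediate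
11 | 4-[2,6-dimethoxy-4-(2,4,6-trimethoxyphenoxy)phenoxy]-2,6-dimethoxyphenol (ABC phenol) | COc1cc(OC)c(Oc2cc(OC)c(Oc3cc(OC)c(O)c(OC)c3)c(OC)c2)c(OC)c1 | intermediate
12 | 2,3,4-trimethoxybenzaldehyde | COc1ccc(C=O)c(OC)c1OC | starting material
13 | 5-bromo-2,3,4-trimethoxybenzaldehyde | COc1c(Br)cc(C=O)c(OC)c1OC | intermediate
14 | 5-bromo-2,3,4-trimethoxyphenyl formate | COc1c(Br)cc(OC=O)c(OC)c1OC | intermediate
15 | 5-bromo-2,3,4-trimethoxyphenol | COc1c(Br)cc(O)c(OC)c1OC | intermediate
16 | 5-bromo-2,3-dimethoxycyclohexa-2,5-diene-1,4-dione | COC1=C(OC)C(=O)C(Br)=CC1=O | intermediate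
17 | 5-(ABC-oxy)-2,3-dimethoxycyclohexa-2,5-diene-1,4-dione | COc1cc(OC)c(Oc2cc(OC)c(Oc3cc(OC)c(OC4=CC(=O)C(OC)=C(OC)C4=O)c(OC)c3)c(OC)c2)c(OC)c1 | intermediate
18 | 5-(ABC-oxy)-2,3-dimethoxybenzene-1,4-diol | COc1cc(OC)c(Oc2cc(OC)c(Oc3cc(OC)c(Oc4cc(O)c(OC)c(OC)c4O)c(OC)c3)c(OC)c2)c(OC)c1 | intermediate
19 | 2-(ABC-oxy)-5,6-dimethoxy-4-(propan-2-yloxy)phenol (ABCD phenol) | COc1cc(OC)c(Oc2cc(OC)c(Oc3cc(OC)c(Oc4cc(OC(C)C)c(OC)c(OC)c4O)c(OC)c3)c(OC)c2)c(OC)c1 | intermediate
20 | 4-fluoro-2,6-dimethoxybenzaldehyde | COc1cc(F)cc(OC)c1C=O | starting material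
21 | 2,6-dimethoxy-4-(ABCD-oxy)benzaldehyde | COc1cc(OC)c(Oc2cc(OC)c(Oc3cc(OC)c(Oc4cc(OC(C)C)c(OC)c(OC)c4Oc4cc(OC)c(C=O)c(OC)c4)c(OC)c3)c(OC)c2)c(OC)c1 | intermediate
22 | 2,6-dimethoxy-4-(ABCD-oxy)phenyl formate | COc1cc(OC)c(Oc2cc(OC)c(Oc3cc(OC)c(Oc4cc(OC(C)C)c(OC)c(OC)c4Oc4cc(OC)c(OC=O)c(OC)c4)c(OC)c3)c(OC)c2)c(OC)c1 | intermediate
23 | 2,6-dimethoxy-4-(ABCD-oxy)phenol (ABCDE phenol) | COc1cc(OC)c(Oc2cc(OC)c(Oc3cc(OC)c(Oc4cc(OC(C)C)c(OC)c(OC)c4Oc4cc(OC)c(O)c(OC)c4)c(OC)c3)c(OC)c2)c(OC)c1 | intermediate
24 | 2,6-dimethoxy-4-(ABCDE-oxy)benzaldehyde | COc1cc(OC)c(Oc2cc(OC)c(Oc3cc(OC)c(Oc4cc(OC(C)C)c(OC)c(OC)c4Oc4cc(OC)c(Oc5cc(OC)c(C=O)c(OC)c5)c(OC)c4)c(OC)c3)c(OC)c2)c(OC)c1 | intermediate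
25 | 2,6-dimethoxy-4-(ABCDE-oxy)phenyl formate | COc1cc(OC)c(Oc2cc(OC)c(Oc3cc(OC)c(Oc4cc(OC(C)C)c(OC)c(OC)c4Oc4cc(OC)c(Oc5cc(OC)c(OC=O)c(OC)c5)c(OC)c4)c(OC)c3)c(OC)c2)c(OC)c1 | intermediate
26 | 2,6-dimethoxy-4-(ABCDE-oxy)phenol (ABCDEF phenol) | COc1cc(OC)c(Oc2cc(OC)c(Oc3cc(OC)c(Oc4cc(OC(C)C)c(OC)c(OC)c4Oc4cc(OC)c(Oc5cc(OC)c(O)c(OC)c5)c(OC)c4)c(OC)c3)c(OC)c2)c(OC)c1 | intermediate
27 | 2,6-dimethoxy-4-(ABCDEF-oxy)benzaldehyde | COc1cc(OC)c(Oc2cc(OC)c(Oc3cc(OC)c(Oc4cc(OC(C)C)c(OC)c(OC)c4Oc4cc(OC)c(Oc5cc(OC)c(Oc6cc(OC)c(C=O)c(OC)c6)c(OC)c5)c(OC)c4)c(OC)c3)c(OC)c2)c(OC)c1 | intermediate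
28 | 2,6-dimethoxy-4-(ABCDEF-oxy)phenyl formate | COc1cc(OC)c(Oc2cc(OC)c(Oc3cc(OC)c(Oc4cc(OC(C)C)c(OC)c(OC)c4Oc4cc(OC)c(Oc5cc(OC)c(Oc6cc(OC)c(OC=O)c(OC)c6)c(OC)c5)c(OC)c4)c(OC)c3)c(OC)c2)c(OC)c1 | intermediate
29 | 2,6-dimethoxy-4-(ABCDEF-oxy)phenol (protected heptamer) | COc1cc(OC)c(Oc2cc(OC)c(Oc3cc(OC)c(Oc4cc(OC(C)C)c(OC)c(OC)c4Oc4cc(OC)c(Oc5cc(OC)c(Oc6cc(OC)c(O)c(OC)c6)c(OC)c5)c(OC)c4)c(OC)c3)c(OC)c2)c(OC)c1 | intermediate
30 | CNP0304148.0, heptamer with rings A to G and seventeen hydroxyls | Oc1cc(O)c(Oc2cc(O)c(Oc3cc(O)c(Oc4cc(O)c(O)c(O)c4Oc4cc(O)c(Oc5cc(O)c(Oc6cc(O)c(O)c(O)c6)c(O)c5)c(O)c4)c(O)c3)c(O)c2)c(O)c1 | target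

## Step count and least certain steps

Total: 19 steps. Longest linear sequence: 16 steps (steps 1 to 7 and 11 to 19); the ring D branch (steps 8 to 10) joins at step 11.

Step 6 (key step, new method). The most likely failures are:
- insertion of nickel that is too slow for benzoates without a coordinating ring nitrogen, so that the ester survives or only 9 forms;
- exchange of aryloxides between nickel centres, which would join the wrong aryl and aryloxide partners;
- catalyst death by bound CO.

The fallback uses known chemistry, sets out from 5 and returns at 11. Phenol 5 is arylated with 20 (Cs2CO3, DMF, 100 °C) to 2,6-dimethoxy-4-(2,4,6-trimethoxyphenoxy)benzaldehyde F1. Baeyer–Villiger oxidation with mCPBA gives 2,6-dimethoxy-4-(2,4,6-trimethoxyphenoxy)phenyl formate F2, which K2CO3 in MeOH cleaves to 2,6-dimethoxy-4-(2,4,6-trimethoxyphenoxy)phenol F3. A second arylation with 20 gives 4-[2,6-dimethoxy-4-(2,4,6-trimethoxyphenoxy)phenoxy]-2,6-dimethoxybenzaldehyde F4. Oxidation to 4-[2,6-dimethoxy-4-(2,4,6-trimethoxyphenoxy)phenoxy]-2,6-dimethoxyphenyl formate F5 and methanolysis deliver 11. These are the same two operations as in steps 13 to 18.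

Step 11. Electron transfer from the very electron-rich phenoxide of 11 to the quinone may compete with substitution, oxidising the phenol and reducing 16; displacement of a quinone methoxy group is a lesser risk. The fallback sets out from 11 and returns at 17, and it forms the ether before any quinone is present. Vilsmeier formylation (POCl3, DMF) of 5-fluoro-1,2,3-trimethoxybenzene F6, taken as purchasable, gives 6-fluoro-2,3,4-trimethoxybenzaldehyde F7. Phenoxide 11 displaces its fluoride (Cs2CO3, DMSO, 120 °C) to give 6-(ABC-oxy)-2,3,4-trimethoxybenzaldehyde F8. mCPBA then gives 6-(ABC-oxy)-2,3,4-trimethoxyphenyl formate F9, and methanolysis gives 6-(ABC-oxy)-2,3,4-trimethoxyphenol F10. PhI(OAc)2 in aqueous MeCN oxidises the 4-methoxyphenol unit of F10 to quinone 17.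

Step 12. Site selectivity between the two hydroxyls of 18 may be incomplete, a second alkylation may follow, and 18 may be reoxidised by traces of air. The fallback sets out from 17 and returns at 19, and it replaces the kinetic differentiation by a protecting-group sequence. Reductive acetylation (Zn dust, Ac2O, NaOAc) gives 2-(ABC-oxy)-5,6-dimethoxybenzene-1,4-diyl diacetate F11. NH4OAc in aqueous MeOH removes the unhindered acetate to give 2-(ABC-oxy)-4-hydroxy-5,6-dimethoxyphenyl acetate F12. Mitsunobu etherification with 2-propanol (PPh3, DIAD) gives 2-(ABC-oxy)-5,6-dimethoxy-4-(propan-2-yloxy)phenyl acetate F13, and K2CO3 in MeOH gives 19.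

Step 19. Cleavage of sixteen ethers may stop short, and the product may be lost to air oxidation or to boron chelates during isolation. The fallback sets out from 29 and returns at 30. The crude product of the BBr3 reaction is not isolated but acetylated (Ac2O, pyridine, DMAP) to the heptadecaacetate of 30 F14, which is stable and can be chromatographed, so that under-cleaved material can be separated and resubmitted. Acid-catalysed methanolysis (HCl in degassed MeOH) then releases 30.

## Further compounds

F1 | step 6 | 2,6-dimethoxy-4-(2,4,6-trimethoxyphenoxy)benzaldehyde | COc1cc(OC)c(Oc2cc(OC)c(C=O)c(OC)c2)c(OC)c1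
F2 | step 6 | 2,6-dimethoxy-4-(2,4,6-trimethoxyphenoxy)phenyl formate | COc1cc(OC)c(Oc2cc(OC)c(OC=O)c(OC)c2)c(OC)c1
F3 | step 6 | 2,6-dimethoxy-4-(2,4,6-trimethoxyphenoxy)phenol | COc1cc(OC)c(Oc2cc(OC)c(O)c(OC)c2)c(OC)c1
F4 | step 6 | 4-[2,6-dimethoxy-4-(2,4,6-trimethoxyphenoxy)phenoxy]-2,6-dimethoxybenzaldehyde | COc1cc(OC)c(Oc2cc(OC)c(Oc3cc(OC)c(C=O)c(OC)c3)c(OC)c2)c(OC)c1
F5 | step 6 | 4-[2,6-dimethoxy-4-(2,4,6-trimethoxyphenoxy)phenoxy]-2,6-dimethoxyphenyl formate | COc1cc(OC)c(Oc2cc(OC)c(Oc3cc(OC)c(OC=O)c(OC)c3)c(OC)c2)c(OC)c1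
F6 | step 11 | 5-fluoro-1,2,3-trimethoxybenzene | COc1cc(F)cc(OC)c1OC
F7 | step 11 | 6-fluoro-2,3,4-trimethoxybenzaldehyde | COc1cc(F)c(C=O)c(OC)c1OC
F8 | step 11 | 6-(ABC-oxy)-2,3,4-trimethoxybenzaldehyde | COc1cc(OC)c(Oc2cc(OC)c(Oc3cc(OC)c(Oc4cc(OC)c(OC)c(OC)c4C=O)c(OC)c3)c(OC)c2)c(OC)c1
F9 | step 11 | 6-(ABC-oxy)-2,3,4-trimethoxyphenyl formate | COc1cc(OC)c(Oc2cc(OC)c(Oc3cc(OC)c(Oc4cc(OC)c(OC)c(OC)c4OC=O)c(OC)c3)c(OC)c2)c(OC)c1
F10 | step 11 | 6-(ABC-oxy)-2,3,4-trimethoxyphenol | COc1cc(OC)c(Oc2cc(OC)c(Oc3cc(OC)c(Oc4cc(OC)c(OC)c(OC)c4O)c(OC)c3)c(OC)c2)c(OC)c1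
F11 | step 12 | 2-(ABC-oxy)-5,6-dimethoxybenzene-1,4-diyl diacetate | COc1cc(OC)c(Oc2cc(OC)c(Oc3cc(OC)c(Oc4cc(OC(C)=O)c(OC)c(OC)c4OC(C)=O)c(OC)c3)c(OC)c2)c(OC)c1
F12 | step 12 | 2-(ABC-oxy)-4-hydroxy-5,6-dimethoxyphenyl acetate | COc1cc(OC)c(Oc2cc(OC)c(Oc3cc(OC)c(Oc4cc(O)c(OC)c(OC)c4OC(C)=O)c(OC)c3)c(OC)c2)c(OC)c1
F13 | step 12 | 2-(ABC-oxy)-5,6-dimethoxy-4-(propan-2-yloxy)phenyl acetate | COc1cc(OC)c(Oc2cc(OC)c(Oc3cc(OC)c(Oc4cc(OC(C)C)c(OC)c(OC)c4OC(C)=O)c(OC)c3)c(OC)c2)c(OC)c1
F14 | step 19 | heptadecaacetate of 30 (every hydroxyl as acetate) | CC(=O)Oc1cc(OC(C)=O)c(Oc2cc(OC(C)=O)c(Oc3cc(OC(C)=O)c(Oc4cc(OC(C)=O)c(OC(C)=O)c(OC(C)=O)c4Oc4cc(OC(C)=O)c(Oc5cc(OC(C)=O)c(Oc6cc(OC(C)=O)c(OC(C)=O)c(OC(C)=O)c6)c(OC(C)=O)c5)c(OC(C)=O)c4)c(OC(C)=O)c3)c(OC(C)=O)c2)c(OC(C)=O)c1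
A1 | alternative 1 | 5-(4-bromo-2,6-dimethoxyphenoxy)-2-(3,4,5-trimethoxyphenoxy)benzene-1,3-diol | Oc1cc(Oc2c(OC)cc(Br)cc2OC)cc(O)c1Oc1cc(OC)c(OC)c(OC)c1
A2 | alternative 1 | 4-(4-bromo-2,6-dimethoxyphenoxy)-6-[(3,4,5-trimethoxyphenoxy)methyl]-2H-pyran-2-one | O=C1C=C(Oc2c(OC)cc(Br)cc2OC)C=C(COc2cc(OC)c(OC)c(OC)c2)O1
A3 | alternative 2 | 2-[4-(benzyloxy)-3,5-dimethoxyphenoxy]-3-ethoxy-5-(2,4,6-trimethoxyphenoxy)phenol | CCOc1cc(Oc2c(OC)cc(OC)cc2OC)cc(O)c1Oc1cc(OC)c(OCc2ccccc2)c(OC)c1
A4 | alternative 2 | 4-[4-(benzyloxy)-3,5-dimethoxyphenoxy]-3-ethoxycyclobut-2-en-1-one | CCOC1=CC(=O)C1Oc1cc(OC)c(OCc2ccccc2)c(OC)c1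
A5 | alternative 2 | 2-(ethynyloxy)-1,3,5-trimethoxybenzene | C#COc1c(OC)cc(OC)cc1OC
A6 | alternative 3 | 2-[4-(benzyloxy)-3,5-dimethoxyphenoxy]benzene-1,3,5-triol | Oc1cc(O)c(Oc2cc(OC)c(OCc3ccccc3)c(OC)c2)c(O)c1
A7 | alternative 3 | methyl 6-[4-(benzyloxy)-3,5-dimethoxyphenoxy]-3,5-dioxohexanoate | COC(=O)CC(=O)CC(=O)COc1cc(OC)c(OCc2ccccc2)c(OC)c1
A8 | alternative 3 | 6-{[4-(benzyloxy)-3,5-dimethoxyphenoxy]methyl}-4-hydroxy-2H-pyran-2-one | O=C1C=C(O)C=C(COc2cc(OC)c(OCc3ccccc3)c(OC)c2)O1
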